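**Strategy.** The 1,2-dioxane carries oxygen at both C3 and C6, so the ring bond C5–C6 joins two carbons of like (acceptor) polarity. It is made by polarity reversal: a chiral siloxycyclopropane serves as a homoenolate (C3–C4–C5, with the C4 ethyl stereocentre pre-set) and attacks the peroxycarbenium ion of the side-chain ketone. In one Lewis acid operation the cyclopropane σ bond forms C5–C6 and the freed oxocarbenium carbon C3 is captured by the peroxide oxygen (O–C3), a formal [3+3] annulation that closes the ring O1–O2–C3–C4–C5–C6. The precursors are a silyl peroxyketal and a (1S,2S)-2-ethylcyclopropyl silyl ether; C3 is later alkylated to the acetic acid arm.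

Key step: step 11

Numbering used: C1 is the carboxyl carbon; C3 (acetic acid arm), C4 (ethyl), C5 and C6 (quaternary) are the ring carbons; O2 sits on C3 and O1 on C6; C7–C14 is the side chain.

Assumption: the enantiomer named for each chiral controller (MIB in step 1, Josiphos in step 5, tartramide in step 8) is taken to give the configuration drawn; should the sense prove opposite, its antipode is used without other change.

Step 1
Reactants: 1 (E)-pent-2-enal; 2 diethylzinc
Product: 3 (3R,4E)-hept-4-en-3-ol
Conditions: Et2Zn, (+)-MIB (cat.), hexanes/toluene, 0 °C; aq. NH4Cl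
Reagents that add atoms: diethylzinc CC[Zn]CC
Why: Amino alcohol-catalysed enantioselective 1,2-addition of a dialkylzinc to an enal, in which the ligand-bound zinc delivers ethyl to the Re face of the aldehyde and so sets the (R)-carbinol centre.

Step 2
Reactants: 3 (3R,4E)-hept-4-en-3-ol; 4 triethyl orthoacetate
Product: 6 ethyl (3R,4E)-3-ethylhept-4-enoate, via ketene acetal 5 (not isolated)
Conditions: MeC(OEt)3 (excess), EtCO2H (cat.), 140 °C, EtOH distilled off
Reagents that add atoms: triethyl orthoacetate CCOC(C)(OCC)OCC
Why: Johnson–Claisen rearrangement, a suprafacial [3,3] shift through a chair with the carbinol ethyl group pseudo-equatorial, which transfers the C–O stereocentre to the new C–C stereocentre (R) and gives the E alkene.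

Step 3
Reactants: 6 ethyl (3R,4E)-3-ethylhept-4-enoate
Product: 7 (3R,4E)-3-ethylhept-4-enal
Conditions: DIBAL-H, CH2Cl2, −78 °C; Rochelle salt
Reagents that add atoms: none
Why: Partial reduction of an ester, which at −78 °C should stop at the aluminium hemiacetal and release the aldehyde on work-up; the β-stereocentre cannot enolise.

Step 4
Reactants: 7 (3R,4E)-3-ethylhept-4-enal; 8 dimethyl (2-oxobutyl)phosphonate
Product: 9 (4E,7R,8E)-7-ethylundeca-4,8-dien-3-one
Conditions: LiCl, i-Pr2NEt, MeCN, rt
Reagents that add atoms: dimethyl (2-oxobutyl)phosphonate CCC(=O)CP(=O)(OC)OC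
Why: Horner–Wadsworth–Emmons olefination under mild LiCl/amine conditions should give the (E)-enone without touching the existing stereocentre.

Step 5
Reactants: 9 (4E,7R,8E)-7-ethylundeca-4,8-dien-3-one; 10 methylmagnesium bromide
Product: 11 (5S,7R,8E)-7-ethyl-5-methylundec-8-en-3-one
Conditions: MeMgBr, CuBr·SMe2 (cat.), (S,R)-Josiphos (cat.), t-BuOMe, −75 °C
Reagents that add atoms: methylmagnesium bromide C[Mg]Br
Why: Copper-catalysed asymmetric conjugate addition of a Grignard reagent to an acyclic enone, in which the chiral copper–diphosphine complex selects the enone face and sets the methyl-bearing centre (S) under catalyst control, the existing centre being remote.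

Step 6
Reactants: 11 (5S,7R,8E)-7-ethyl-5-methylundec-8-en-3-one; 12 trimethyl orthoformate
Product: 13 (3E,5R,7S)-5-ethyl-9,9-dimethoxy-7-methylundec-3-ene
Conditions: HC(OMe)3, PPTS (cat.), MeOH, rt
Reagents that add atoms: trimethyl orthoformate COC(OC)OC
Why: Acid-catalysed ketalisation driven by the orthoformate as dehydrating methoxy donor; no stereocentre is created.

Step 7
Reactants: 13 (3E,5R,7S)-5-ethyl-9,9-dimethoxy-7-methylundec-3-ene; 14 hydrogen peroxide; 16 chlorotriethylsilane
Product: 17 triethyl{[(5S,7R,8E)-7-ethyl-3-methoxy-5-methylundec-8-en-3-yl]peroxy}silane (both C3 epimers), via methoxy hydroperoxide 15 (not isolated)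
Conditions: anhydrous H2O2 in Et2O (limited excess), CSA (cat.), 0 °C; then Et3SiCl, imidazole, DMF, 0 °C
Reagents that add atoms: hydrogen peroxide OO; chlorotriethylsilane CC[Si](Cl)(CC)CC
Why: Acid-catalysed perhydrolysis of a ketal (exchange of one methoxy group for OOH through the oxocarbenium ion) followed by O-silylation of the hydroperoxide; the ketal centre forms as a mixture, which is irrelevant because step 11 ionises it.

Step 8
Reactants: 18 (E)-but-1-en-1-ylboronic acid; 19 (2S,3S)-N,N,N′,N′-tetramethyltartramide
Product: 20 (4S,5S)-2-[(E)-but-1-en-1-yl]-N,N,N′,N′-tetramethyl-1,3,2-dioxaborolane-4,5-dicarboxamide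
Conditions: MgSO4, CH2Cl2, rt
Reagents that add atoms: (2S,3S)-N,N,N′,N′-tetramethyltartramide CN(C)C(=O)[C@@H](O)[C@H](O)C(=O)N(C)C
Why: Condensation of a boronic acid with a 1,2-diol to the cyclic boronic ester, driven by the drying agent, which installs the tartramide auxiliary.

Step 9
Reactants: 20 the alkenylboronic ester; 21 diiodomethane; 14 hydrogen peroxide
Product: 23 (1S,2S)-2-ethylcyclopropan-1-ol, via cyclopropylboronate 22 (not isolated)
Conditions: Zn(Cu), CH2I2, Et2O, reflux; then 30% H2O2, KHCO3, THF/H2O, 0 °C
Reagents that add atoms: diiodomethane ICI; hydrogen peroxide OO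
Why: Simmons–Smith cyclopropanation is stereospecific (E alkene gives the trans ring) and the tartramide, whose amide carbonyls guide the zinc carbenoid, selects the alkene face; oxidation of the C–B bond proceeds with retention and should give the (1S,2S)-cyclopropanol.

Step 10
Reactants: 23 (1S,2S)-2-ethylcyclopropan-1-ol; 16 chlorotriethylsilane
Product: 24 triethyl{[(1S,2S)-2-ethylcyclopropyl]oxy}silane
Conditions: Et3SiCl, imidazole, CH2Cl2, 0 °C
Reagents that add atoms: chlorotriethylsilane CC[Si](Cl)(CC)CC
Why: O-Silylation with a silyl chloride and imidazole is mild enough not to open the cyclopropanol and leaves both stereocentres untouched.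

Step 11
Reactants: 17 the silyl peroxyketal; 24 triethyl{[(1S,2S)-2-ethylcyclopropyl]oxy}silane
Product: 27 triethyl{[(4S,6R)-4,6-diethyl-6-[(2S,4R,5E)-4-ethyl-2-methyloct-5-en-1-yl]-1,2-dioxan-3-yl]oxy}silane (both C3 anomers, formed together with its 6S epimer), via peroxycarbenium ion 25 (not isolated), via oxocarbenium ion 26 (not isolated)
Conditions: 24 (3 equiv), TMSOTf (0.2 equiv), 2,6-di-tert-butyl-4-methylpyridine (0.3 equiv), CH2Cl2, −78 °C
Reagents that add atoms: triethyl{[(1S,2S)-2-ethylcyclopropyl]oxy}silane CC[C@H]1C[C@@H]1O[Si](CC)(CC)CC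
Why: Proposed new method: TMSOTf ionises the methoxy group of 17 to peroxycarbenium ion 25, whose carbon is attacked by the oxygen-activated C(O)–CH2 σ bond of siloxycyclopropane 24 (a homoenolate equivalent) at its unsubstituted CH2 corner, forming C5–C6 and unveiling silyl-oxocarbenium ion 26, which the silylperoxy oxygen then captures with loss of Et3Si+ (the chain carrier), forming O2–C3. The closest known reaction types are the Lewis acid [3+2] annulation of silyl peroxyketals with alkenes to 1,2-dioxolanes (the same sequence of peroxycarbenium addition, cation and peroxide closure), Hosomi–Sakurai and Mukaiyama additions to peroxycarbenium ions, and the electrophilic ring opening of siloxycyclopropanes; replacing the alkene by a donor cyclopropane enlarges the annulation to [3+3]. The one ring formed, the 1,2-dioxane, closes by 6-exo-trig attack of oxygen on the exocyclic C3=O+ bond. C4 is the ethyl-bearing cyclopropane carbon, none of whose bonds is broken, so its (S) configuration is carried over from 24; C3 forms as an anomeric mixture that step 12 erases; C6 forms in the intermolecular C–C bond formation, where nothing in the substrate tells the ethyl arm from the 2-methylalkyl arm, so both C6 epimers are expected and the (6S) epimer has to be removed after step 12. The step needs attack at the CH2 rather than the CHEt corner (secured by the bulk of the tertiary cation; the bond between the two non-oxygenated ring carbons stays intact because only bonds to the oxygen-bearing carbon open to a stabilised cation) and intermolecular capture of 25 faster than six-ring capture by the remote 1,2-disubstituted alkene (secured by the higher nucleophilicity of the donor cyclopropane, its excess and −78 °C).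

Step 12
Reactants: 27 the 3-silyloxy-1,2-dioxane; 28 tert-butyl[(1-methoxyethenyl)oxy]dimethylsilane
Product: 30 methyl 2-[(3S,4S,6R)-4,6-diethyl-6-[(2S,4R,5E)-4-ethyl-2-methyloct-5-en-1-yl]-1,2-dioxan-3-yl]acetate, via cyclic peroxycarbenium ion 29 (not isolated)
Conditions: 28 (3 equiv), TMSOTf (0.3 equiv), CH2Cl2, −78 °C; 6S epimer removed by chromatography
Reagents that add atoms: tert-butyl[(1-methoxyethenyl)oxy]dimethylsilane C=C(OC)O[Si](C)(C)C(C)(C)C
Why: Lewis acid ionisation of a cyclic peroxyacetal to a peroxycarbenium ion and Mukaiyama-type capture by a silyl ketene acetal; the ion should adopt the half-chair with the C4 ethyl group and the C6 side chain pseudo-equatorial and be attacked axially, on the face away from the axial C6 ethyl group, which gives the 3,4-cis (3S) acetate.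

Step 13
Reactants: 30 the methyl ester; 31 lithium hydroxide
Product: 32 2-[(3S,4S,6R)-4,6-diethyl-6-[(2S,4R,5E)-4-ethyl-2-methyloct-5-en-1-yl]-1,2-dioxan-3-yl]acetic acid
Conditions: LiOH, THF/H2O, 0 °C to rt; then dilute HCl to pH 3
Reagents that add atoms: lithium hydroxide [Li+].[OH-]
Why: Saponification of a methyl ester at low temperature, where hydroxide attack at the ester carbonyl should outrun enolisation and β-elimination of the peroxide; no stereocentre is touched.

**Compound list**

1 | (E)-pent-2-enal | CC/C=C/C=O | starting material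
2 | diethylzinc | CC[Zn]CC | starting material
3 | (3R,4E)-hept-4-en-3-ol | CC[C@@H](O)/C=C/CC | intermediate
4 | triethyl orthoacetate | CCOC(C)(OCC)OCC | starting material
5 | (3R,4E)-3-[(1-ethoxyethenyl)oxy]hept-4-ene (ketene acetal) | CC[C@@H](OC(=C)OCC)/C=C/CC | intermediate (not isolated)
6 | ethyl (3R,4E)-3-ethylhept-4-enoate | CC/C=C/[C@H](CC)CC(=O)OCC | intermediate
7 | (3R,4E)-3-ethylhept-4-enal | CC/C=C/[C@H](CC)CC=O | intermediate
8 | dimethyl (2-oxobutyl)phosphonate | CCC(=O)CP(=O)(OC)OC | starting material
9 | (4E,7R,8E)-7-ethylundeca-4,8-dien-3-one | CC/C=C/[C@H](CC)C/C=C/C(=O)CC | intermediate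
10 | methylmagnesium bromide | C[Mg]Br | starting material
11 | (5S,7R,8E)-7-ethyl-5-methylundec-8-en-3-one | CC/C=C/[C@H](CC)C[C@H](C)CC(=O)CC | intermediate
12 | trimethyl orthoformate | COC(OC)OC | starting material
13 | (3E,5R,7S)-5-ethyl-9,9-dimethoxy-7-methylundec-3-ene | CC/C=C/[C@H](CC)C[C@H](C)CC(CC)(OC)OC | intermediate
14 | hydrogen peroxide | OO | starting material
15 | (5S,7R,8E)-7-ethyl-3-methoxy-5-methylundec-8-en-3-yl hydroperoxide (both C3 epimers) | CC/C=C/[C@H](CC)C[C@H](C)CC(CC)(OC)OO | intermediate (not isolated)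
16 | chlorotriethylsilane | CC[Si](Cl)(CC)CC | starting material
17 | triethyl{[(5S,7R,8E)-7-ethyl-3-methoxy-5-methylundec-8-en-3-yl]peroxy}silane (both C3 epimers) | CC/C=C/[C@H](CC)C[C@H](C)CC(CC)(OC)OO[Si](CC)(CC)CC | intermediate
18 | (E)-but-1-en-1-ylboronic acid | CC/C=C/B(O)O | starting material
19 | (2S,3S)-N,N,N′,N′-tetramethyltartramide | CN(C)C(=O)[C@@H](O)[C@H](O)C(=O)N(C)C | starting material
20 | (4S,5S)-2-[(E)-but-1-en-1-yl]-N,N,N′,N′-tetramethyl-1,3,2-dioxaborolane-4,5-dicarboxamide | CC/C=C/B1O[C@@H]([C@H](O1)C(=O)N(C)C)C(=O)N(C)C | intermediate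
21 | diiodomethane | ICI | starting material
22 | (4S,5S)-2-[(1S,2S)-2-ethylcyclopropyl]-N,N,N′,N′-tetramethyl-1,3,2-dioxaborolane-4,5-dicarboxamide | CC[C@H]1C[C@@H]1B2O[C@@H]([C@H](O2)C(=O)N(C)C)C(=O)N(C)C | intermediate (not isolated)
23 | (1S,2S)-2-ethylcyclopropan-1-ol | CC[C@H]1C[C@@H]1O | intermediate
24 | triethyl{[(1S,2S)-2-ethylcyclopropyl]oxy}silane | CC[C@H]1C[C@@H]1O[Si](CC)(CC)CC | intermediate
25 | peroxycarbenium ion of ketone 11, O-(triethylsilyloxy)oxocarbenium | CC/C=C/[C@H](CC)C[C@H](C)CC(CC)=[O+]O[Si](CC)(CC)CC | intermediate (not isolated)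
26 | ring-opened O-triethylsilyl oxocarbenium ion (C5–C6 formed, C3=O+, both C6 epimers) | CC/C=C/[C@H](CC)C[C@H](C)CC(CC)(C[C@H](CC)C=[O+][Si](CC)(CC)CC)OO[Si](CC)(CC)CC | intermediate (not isolated)
27 | triethyl{[(4S,6R)-4,6-diethyl-6-[(2S,4R,5E)-4-ethyl-2-methyloct-5-en-1-yl]-1,2-dioxan-3-yl]oxy}silane (C3 anomers; accompanied by the 6S epimer) | CC/C=C/[C@H](CC)C[C@H](C)C[C@]1(CC)C[C@H](CC)C(O[Si](CC)(CC)CC)OO1 | intermediate
28 | tert-butyl[(1-methoxyethenyl)oxy]dimethylsilane | C=C(OC)O[Si](C)(C)C(C)(C)C | starting material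
29 | (4S,6R)-4,6-diethyl-6-[(2S,4R,5E)-4-ethyl-2-methyloct-5-en-1-yl]-1,2-dioxan-3-ylium (cyclic peroxycarbenium ion) | CC/C=C/[C@H](CC)C[C@H](C)C[C@]1(CC)C[C@H](CC)C=[O+]O1 | intermediate (not isolated)
30 | methyl 2-[(3S,4S,6R)-4,6-diethyl-6-[(2S,4R,5E)-4-ethyl-2-methyloct-5-en-1-yl]-1,2-dioxan-3-yl]acetate | CC/C=C/[C@H](CC)C[C@H](C)C[C@]1(CC)C[C@H](CC)[C@H](CC(=O)OC)OO1 | intermediate
31 | lithium hydroxide | [Li+].[OH-] | starting material
32 | 2-[(3S,4S,6R)-4,6-diethyl-6-[(2S,4R,5E)-4-ethyl-2-methyloct-5-en-1-yl]-1,2-dioxan-3-yl]acetic acid | CC/C=C/[C@H](CC)C[C@H](C)C[C@]1(CC)C[C@H](CC)[C@H](CC(=O)O)OO1 | target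

**Step count.** Total: 13 steps (steps 1–7 and 8–10 converge in step 11). Longest linear sequence: 10 steps (1–7, then 11–13).

**Steps most likely to fail**

Step 11 (Proposed new method). The donor cyclopropane may be too weak a σ-nucleophile, so that the peroxycarbenium ion is consumed by capture through the remote alkene or by fragmentation; in addition the intermolecular C–C bond formation offers no facial control at C6, so half of the material may be lost as the 6S epimer. Fallback with known chemistry, setting out from 17 and returning at 27: Hosomi–Sakurai allylation of the same peroxycarbenium ion (TMSOTf, CH2Cl2, −78 °C) with trimethyl(2-methylidenebutyl)silane F1 (made from 2-bromobut-1-ene and Me3SiCH2MgCl with a nickel catalyst) should give the homoallyl silyl peroxide F2. Hydroboration of its 1,1-disubstituted alkene with 9-BBN, which discriminates against the internal E alkene, and oxidation with NaBO3 should give the primary alcohol F3. Dess–Martin oxidation then gives the γ-silylperoxy aldehyde F4, which with catalytic Et3SiOTf should isomerise by silyl transfer and ring closure to 27. In this fallback C4 is no longer reagent-controlled, so the C4 and C6 epimers would all have to be separated at the stage of 30.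

Step 12. Ionisation could take the wrong course (loss of the ring peroxide oxygen instead of the silyloxy group), the Lewis acid could fragment the peroxide, or the axial preference at C3 could be too small. Fallback, setting out from 27 and returning at 30: mild hydrolysis (AcOH/THF/H2O) to the peroxyhemiacetal, (4S,6R)-4,6-diethyl-6-[(2S,4R,5E)-4-ethyl-2-methyloct-5-en-1-yl]-1,2-dioxan-3-ol F5. Horner–Wadsworth–Emmons reaction with trimethyl phosphonoacetate (LiCl, DBU, MeCN) opens it to the hydroperoxy enoate, methyl (2E,4S,6R,8S,10R,11E)-4,6,10-triethyl-6-hydroperoxy-8-methyltetradeca-2,11-dienoate F6. This should reclose to 30 by intramolecular oxa-Michael addition (Et2NH, CF3CH2OH); C3 is then set by the cyclisation and its epimer would need separation.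

Step 13. Base may deprotonate C2 of the ester and expel the peroxide (retro-oxa-Michael) with loss of configuration at C3, or cleave the peroxide at C3–H. Fallback that avoids any ester hydrolysis, setting out from 27 and returning at 32: under the conditions of step 12 use ketene bis(trimethylsilyl) acetal F7 (from trimethylsilyl acetate, LDA and Me3SiCl) in place of 28. The trimethylsilyl ester F8 that results is cleaved by water on work-up to give 32 directly, and the 6S epimer is then removed at the stage of the acid.

**Further compounds**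

F1 | step 11 | trimethyl(2-methylidenebutyl)silane | C=C(CC)C[Si](C)(C)C
F2 | step 11 | triethyl{[(3E,5R,7S)-5,9-diethyl-7-methyl-11-methylidenetridec-3-en-9-yl]peroxy}silane (both C9 epimers) | CC/C=C/[C@H](CC)C[C@H](C)CC(CC)(CC(=C)CC)OO[Si](CC)(CC)CC
F3 | step 11 | (6S,8R,9E)-2,4,8-triethyl-6-methyl-4-[(triethylsilyl)peroxy]dodec-9-en-1-ol (C2 and C4 epimers) | CC/C=C/[C@H](CC)C[C@H](C)CC(CC)(CC(CC)CO)OO[Si](CC)(CC)CC
F4 | step 11 | (6S,8R,9E)-2,4,8-triethyl-6-methyl-4-[(triethylsilyl)peroxy]dodec-9-enal (C2 and C4 epimers) | CC/C=C/[C@H](CC)C[C@H](C)CC(CC)(CC(CC)C=O)OO[Si](CC)(CC)CC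
F5 | step 12 | (4S,6R)-4,6-diethyl-6-[(2S,4R,5E)-4-ethyl-2-methyloct-5-en-1-yl]-1,2-dioxan-3-ol | CC/C=C/[C@H](CC)C[C@H](C)C[C@]1(CC)C[C@H](CC)C(O)OO1
F6 | step 12 | methyl (2E,4S,6R,8S,10R,11E)-4,6,10-triethyl-6-hydroperoxy-8-methyltetradeca-2,11-dienoate | CC/C=C/[C@H](CC)C[C@H](C)C[C@](CC)(C[C@H](CC)/C=C/C(=O)OC)OO
F7 | step 13 | ketene bis(trimethylsilyl) acetal, 1,1-bis(trimethylsilyloxy)ethene | C=C(O[Si](C)(C)C)O[Si](C)(C)C
F8 | step 13 | trimethylsilyl 2-[(3S,4S,6R)-4,6-diethyl-6-[(2S,4R,5E)-4-ethyl-2-methyloct-5-en-1-yl]-1,2-dioxan-3-yl]acetate | CC/C=C/[C@H](CC)C[C@H](C)C[C@]1(CC)C[C@H](CC)[C@H](CC(=O)O[Si](C)(C)C)OO1
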